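**Retrosynthetic overview**
- The C3–Br bond is made last by electrophilic bromination of free 5,7-dibromoindole, which comes from its N-tosyl derivative by cleavage of the sulfonyl group.
- The pyrrole ring is the only ring built. It is closed at C2=C3 by ring-closing metathesis of an N-tosyl-N-propenyl-2-vinylaniline; the benzene ring with both bromines (C5, C7) comes intact from the starting aldehyde.
- The metathesis diene comes from 2-amino-3,5-dibromobenzaldehyde: the aldehyde carbon becomes C3 (Wittig methylenation) and nitrogen receives tosyl, then allyl, which is isomerised to propenyl (C2).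
- Feature relied on: before bromination, C2 and C3 are an unsubstituted CH=CH unit flanked by N1 and C3a of the pyrrole ring, so this ring can be closed as an alkene between a vinyl group on C3a and an alkenyl group on N1.

Key step: step 5

Assumption: the propenyl group of compound 9 is drawn as (E); the isomerisation is expected to give a mixture of geometric isomers, which would be used as such because the propenyl terminus is expelled as propene in step 5.

**Route**

Step 1
Reactants: 1 2-amino-3,5-dibromobenzaldehyde; 2 methyltriphenylphosphonium bromide
Product: 4 2,4-dibromo-6-vinylaniline, via methylenetriphenylphosphorane 3 (not isolated)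
Conditions: MePPh3Br, KOtBu, THF, 0 °C to rt
Reagents that add atoms: 2 methyltriphenylphosphonium bromide, C[P+](c1ccccc1)(c1ccccc1)c1ccccc1.[Br-]
Why: Wittig olefination, in which the non-stabilised ylide 3 adds to the aldehyde and the oxaphosphetane collapses to the terminal alkene, while the weakly acidic, electron-poor ArNH2 neither quenches the ylide nor needs protection, as in the known methylenation of 2-aminobenzaldehydes.

Step 2
Reactants: 4 2,4-dibromo-6-vinylaniline; 5 4-toluenesulfonyl chloride
Product: 6 N-(2,4-dibromo-6-vinylphenyl)-4-methylbenzenesulfonamide
Conditions: TsCl, pyridine, DMAP (cat.), 60 °C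
Reagents that add atoms: 5 4-toluenesulfonyl chloride, Cc1ccc(cc1)S(Cl)(=O)=O
Why: N-Sulfonylation of the aniline (Hinsberg-type sulfonamide formation) through the N-sulfonylpyridinium species formed from TsCl and DMAP, which should be electrophilic enough for this doubly ortho-substituted, weakly nucleophilic amine, the vinyl group and aryl bromides being inert.

Step 3
Reactants: 6 N-(2,4-dibromo-6-vinylphenyl)-4-methylbenzenesulfonamide; 7 allyl bromide
Product: 8 N-allyl-N-(2,4-dibromo-6-vinylphenyl)-4-methylbenzenesulfonamide
Conditions: allyl bromide, K2CO3, DMF, rt to 50 °C
Reagents that add atoms: 7 allyl bromide, C=CCBr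
Why: SN2 N-alkylation, in which carbonate deprotonates the acidic N-aryl sulfonamide N–H and the anion displaces bromide from the unhindered allylic halide, nitrogen being the only nucleophilic site.

Step 4
Reactants: 8 N-allyl-N-(2,4-dibromo-6-vinylphenyl)-4-methylbenzenesulfonamide
Product: 9 N-(2,4-dibromo-6-vinylphenyl)-N-[(E)-prop-1-enyl]-4-methylbenzenesulfonamide
Conditions: RuHCl(CO)(PPh3)3 (5 mol%), toluene, 110 °C
Reagents that add atoms: none
Why: Ruthenium hydride-catalysed olefin isomerisation (hydrometalation/β-hydride elimination) moves the allyl double bond into conjugation with nitrogen to give the thermodynamically preferred enamide, a known transformation of N-allyl sulfonamides, whereas the styrene vinyl group has no allylic hydrogen and cannot migrate.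

Step 5
Reactants: 9 N-(2,4-dibromo-6-vinylphenyl)-N-[(E)-prop-1-enyl]-4-methylbenzenesulfonamide
Product: 10 5,7-dibromo-1-tosylindole
Conditions: second-generation Grubbs catalyst (H2IMes)(PCy3)Cl2Ru=CHPh (5–10 mol%), toluene (0.01 M), 80 °C
Reagents that add atoms: none
Why: Ring-closing olefin metathesis of an enamide–styrene diene, a known route to N-sulfonylindoles. The ruthenium benzylidene should first exchange onto the unhindered styrene CH=CH2 to give an aryl-substituted alkylidene Ru=CH–Ar, which adds intramolecularly across the N–CH=CH–CH3 double bond to a ruthenacyclobutane and cycloreverts, so that the benzylic carbon (C3) and the N-bound carbon (C2) become doubly bonded and Ru=CHCH3 leaves, to be turned over as propene. The pyrrole ring is thus closed as a five-membered ring at C2=C3 by intramolecular [2+2] cycloaddition/cycloreversion between two alkenes held ortho on the benzene ring through C3a–C7a–N1, and the gain of indole aromaticity makes the closure irreversible. No stereocenter is formed and the geometry of the propenyl group is erased. The step needs ring closure to win over intermolecular styrene homodimerisation and needs the other groups to stay passive: ortho placement plus dilution favours closure, the N-sulfonyl group keeps nitrogen from turning the catalyst into a dormant Fischer-type aminocarbene, and aryl C–Br bonds do not react with ruthenium alkylidenes. The main uncertainty is steric, since the tosyl group must swing toward the C7 bromine as the ring flattens.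

Step 6
Reactants: 10 5,7-dibromo-1-tosylindole
Product: 11 5,7-dibromo-1H-indole
Conditions: KOH, MeOH/THF/H2O, 60 °C
Reagents that add atoms: none
Why: Base-mediated N-desulfonylation, in which hydroxide attacks sulfur and expels the indolide, a leaving group improved by the two ring bromines and by relief of the tosyl/C7-bromine clash, while the aryl bromides are untouched and the water present destroys any methyl tosylate before it can N-methylate the product.

Step 7
Reactants: 11 5,7-dibromo-1H-indole
Product: 12 3,5,7-tribromo-1H-indole
Conditions: NBS (1.0 equiv), DMF, 0 °C, dark
Reagents that add atoms: N-bromosuccinimide, O=C1CCC(=O)N1Br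
Why: Electrophilic aromatic substitution, in which C3 as the enamine-like, most nucleophilic carbon of a free NH indole takes up bromine from NBS faster than C2 or the deactivated benzo positions C4 and C6, so that one equivalent at low temperature should stop at the 3-bromo compound.

**Compound list**
1 | 2-amino-3,5-dibromobenzaldehyde | Nc1c(Br)cc(Br)cc1C=O | starting material
2 | methyltriphenylphosphonium bromide | C[P+](c1ccccc1)(c1ccccc1)c1ccccc1.[Br-] | starting material
3 | methylenetriphenylphosphorane | C=P(c1ccccc1)(c1ccccc1)c1ccccc1 | intermediate
4 | 2,4-dibromo-6-vinylaniline | Nc1c(Br)cc(Br)cc1C=C | intermediate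
5 | 4-toluenesulfonyl chloride | Cc1ccc(cc1)S(Cl)(=O)=O | starting material
6 | N-(2,4-dibromo-6-vinylphenyl)-4-methylbenzenesulfonamide | Cc1ccc(cc1)S(=O)(=O)Nc1c(Br)cc(Br)cc1C=C | intermediate
7 | allyl bromide | C=CCBr | starting material
8 | N-allyl-N-(2,4-dibromo-6-vinylphenyl)-4-methylbenzenesulfonamide | C=CCN(c1c(Br)cc(Br)cc1C=C)S(=O)(=O)c1ccc(C)cc1 | intermediate
9 | N-(2,4-dibromo-6-vinylphenyl)-N-[(E)-prop-1-enyl]-4-methylbenzenesulfonamide | C/C=C/N(c1c(Br)cc(Br)cc1C=C)S(=O)(=O)c1ccc(C)cc1 | intermediate
10 | 5,7-dibromo-1-tosylindole | Cc1ccc(cc1)S(=O)(=O)n1ccc2cc(Br)cc(Br)c21 | intermediate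
11 | 5,7-dibromo-1H-indole | Brc1cc(Br)c2[nH]ccc2c1 | intermediate
12 | 3,5,7-tribromo-1H-indole | Brc1cc(Br)c2[nH]cc(Br)c2c1 | target

**Step count**
Total steps: 7. Longest linear sequence: 7 steps (1 → 4 → 6 → 8 → 9 → 10 → 11 → 12).

**Steps most likely to fail, with fallbacks**

Step 5. The ring closure may be outrun by intermolecular metathesis of the styrene (oligomers, stilbene-type dimers), or may stall because the tosyl group and the C7 bromine resist the flattening needed in the metallacycle. The fallback sets out from compound 6 and comes back at compound 10. The N–H sulfonamide with its ortho vinyl group would be cyclised oxidatively in a Hegedus-type aza-Wacker reaction with catalytic PdCl2(MeCN)2 (divalent palladium), 1,4-benzoquinone and LiCl in THF at reflux. Aminopalladation of the vinyl group by the sulfonamide nitrogen and β-hydride elimination form the N1–C2 bond and the C2=C3 double bond; benzoquinone reoxidises the zerovalent palladium before it can insert into the aryl bromides. No new compound is made (F0).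

Step 4. The double-bond migration may stop short of full conversion, or the ruthenium hydride may consume the styrene by oligomerisation at 110 °C. The fallback sets out from compound 6 and comes back at compound 10, replacing the propenyl group by a vinyl group made without a metal hydride. Alkylation of 6 with excess 1,2-dibromoethane (K2CO3, DMF, 60 °C) should give N-(2-bromoethyl)-N-(2,4-dibromo-6-vinylphenyl)-4-methylbenzenesulfonamide F1. E2 elimination with KOtBu in THF at 0 °C should give N-(2,4-dibromo-6-vinylphenyl)-4-methyl-N-vinylbenzenesulfonamide F2. Ring-closing metathesis of F2 with the second-generation Grubbs catalyst (H2IMes)(PCy3)Cl2Ru=CHPh in dilute toluene then closes the same C2=C3 bond with loss of ethene to give 10.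

Step 2. Sulfonylation may stall on the hindered, weakly nucleophilic amine, or run unevenly to mixtures of mono- and bis-sulfonylated material. The fallback sets out from compound 4 and comes back at compound 6. The aniline would be deprotonated with excess NaH in THF/DMF and driven with excess TsCl fully to the sulfonimide N-(2,4-dibromo-6-vinylphenyl)-4-methyl-N-(4-methylphenylsulfonyl)benzenesulfonamide F3. One sulfonyl group would then be cleaved with KOH in MeOH/THF at rt; the sulfonamide anion is a good leaving group, so the cleavage should stop cleanly at 6.

**Further compounds**
F0 | step 5 | none | none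
F1 | step 4 | N-(2-bromoethyl)-N-(2,4-dibromo-6-vinylphenyl)-4-methylbenzenesulfonamide | BrCCN(c1c(Br)cc(Br)cc1C=C)S(=O)(=O)c1ccc(C)cc1
F2 | step 4 | N-(2,4-dibromo-6-vinylphenyl)-4-methyl-N-vinylbenzenesulfonamide | C=CN(c1c(Br)cc(Br)cc1C=C)S(=O)(=O)c1ccc(C)cc1
F3 | step 2 | N-(2,4-dibromo-6-vinylphenyl)-4-methyl-N-(4-methylphenylsulfonyl)benzenesulfonamide | Cc1ccc(cc1)S(=O)(=O)N(c1c(Br)cc(Br)cc1C=C)S(=O)(=O)c1ccc(C)cc1
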